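**Plan**

- Retrosynthetic cuts, in order: the C3–O ester bond (angelic acid); the C11–O bond together with the C6=C7 unsaturation (ene reaction of a 7(11)-isopropylidene ketone); C7–C11 (acetone aldol); the C4–O and C3–H bonds (enol ether oxidation and hydride reduction of a Δ4-3-ketone); the C8–C9/C9–C10 pair (taking out C9 contracts ring B to a cyclopentanone); C4–C5 (aldol condensation); C1–C10 (Michael addition).
- Enabling feature: C10 is a quaternary, methyl-bearing carbon whose neighbours C5 (ring fusion) and, once C9 is removed, C8 (ketone) are both at the carbonyl oxidation level. C5–C6–C7–C8–C10 is therefore a 2-methylcyclopentane-1,3-dione with two enantiotopic carbonyls, and ring A (C1–C5, C10) can close onto one of them.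
- Forward order: the C1–C4/C15 chain is joined by Michael addition, ring A closes in the amino-acid aldol, ring B is enlarged from five to six members by insertion of C9, ring A is reduced and oxygenated, ring B receives C11–C13 and its unsaturation, and the ester is made last.
- Stereochemistry: C10 from the (S)-phenylalanine-controlled choice between the two ring carbonyls; C5 from axial protonation in the Li/NH3 reduction (trans-decalin); C4 from epoxidation of the silyl enol ether opposite the axial C10 methyl; C3 from axial hydride delivery; the Z ester geometry comes in with angelic acid.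

Key step: step 2

Remark: atoms carry the eudesmane numbers of the target throughout (C14 on C10, C15 on C4, C11–C13 on C7; in the hydrindane compounds C8 is bonded directly to C10), α is the face opposite the C10 methyl, and where a centre is erased in the following step (C4 of the bicyclic ketol, C8 of the hydroxy selenide, C7 of the acetone aldol) either epimer serves and one is drawn or the centre is left undefined.

Step 1
Reactants: 1 2-methylcyclopentane-1,3-dione; 2 ethyl vinyl ketone
Product: 3 2-methyl-2-(3-oxopentyl)cyclopentane-1,3-dione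
Conditions: H2O, 20–25 °C, several days
Reagents that add atoms: none
Why: Michael addition in which the acidic cyclic 1,3-dione, self-catalysed in water through its enol, adds through C10 to the vinyl ketone, forming the C1–C10 bond and an achiral quaternary centre flanked by two enantiotopic carbonyls.

Step 2
Reactants: 3 2-methyl-2-(3-oxopentyl)cyclopentane-1,3-dione
Product: 5 (S)-4,7a-dimethyl-2,3,7,7a-tetrahydro-1H-indene-1,5(6H)-dione, via bicyclic ketol 4 (not isolated)
Conditions: (S)-phenylalanine (1.0 equiv), (1S)-(+)-10-camphorsulfonic acid (0.5 equiv), DMF, 30 → 70 °C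
Reagents that add atoms: none
Why: The primary amine of (S)-phenylalanine condenses with the side-chain ketone C3, the enamine carbon C4 attacks one ring carbonyl (C5), and acid-promoted loss of water from ketol 4 gives the C4=C5 enone; this is the Hajos–Parrish–Eder–Sauer–Wiechert aldol condensation in its phenylalanine/sulfonic acid form for ethyl ketones. Ring A (C1–C5, C10) closes in the 6-(enolendo)-exo-trig mode. The only stereocentre that emerges, C10, is already present as a prochiral quaternary carbon and should become (S) because the carboxylic acid of the enamine-bound catalyst hydrogen-bonds to, and so activates, only one of the two ring carbonyls in a chair-like transition state. The step needs selection between two enantiotopic carbonyls, which the chiral amino acid supplies, and selection between the two α-carbons of the side-chain ketone, which the substrate secures because only C4 reaches a ring carbonyl through a six-membered transition state (C2 would have to close a four-membered ring). A primary amino acid is chosen because an ethyl ketone forms the required trisubstituted enamine poorly with a secondary amine.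

Step 3
Reactants: 5 (S)-4,7a-dimethyl-2,3,7,7a-tetrahydro-1H-indene-1,5(6H)-dione
Product: 6 (1S,7aS)-1-hydroxy-4,7a-dimethyl-1-[(phenylselanyl)methyl]-1,2,3,6,7,7a-hexahydro-5H-inden-5-one
Conditions: (PhSe)2CH2, n-BuLi, THF, −78 °C; then enedione 5 added slowly (1.0 equiv of reagent), −78 °C; aq NH4Cl
Reagents that add atoms: bis(phenylselanyl)methane, C([Se]c1ccccc1)[Se]c1ccccc1
Why: Selenium–lithium exchange gives PhSeCH2Li, a weakly basic but strongly nucleophilic carbanion that should add to the isolated cyclopentanone carbonyl C8 faster than to the enone carbonyl C3, which is deactivated by conjugation with the tetrasubstituted C4=C5 bond and flanked by the C15 methyl (the order of reactivity that lets borohydride reduce only the saturated carbonyl of such enediones); attack anti to the angular methyl gives the 8β-ol, a centre erased in step 4 (1,2-addition of an α-seleno organolithium to a ketone).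

Step 4
Reactants: 6 (1S,7aS)-1-hydroxy-4,7a-dimethyl-1-[(phenylselanyl)methyl]-1,2,3,6,7,7a-hexahydro-5H-inden-5-one
Product: 7 (R)-1,4a-dimethyl-4,4a,7,8-tetrahydronaphthalene-2,6(3H,5H)-dione
Conditions: AgBF4, neutral Al2O3, CH2Cl2, 0 → 25 °C
Reagents that add atoms: none
Why: Silver binds selenium and turns PhSe into a leaving group, and the C8–C10 bond shifts to the exocyclic CH2 as C8–O becomes the carbonyl (semipinacol-type ring enlargement of a β-hydroxy selenide); the quaternary, allylic C10 should migrate in preference to the C7 methylene and does so with retention, so the new carbon becomes C9 between C8 and C10 and the C10 configuration is untouched.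

Step 5
Reactants: 7 (R)-1,4a-dimethyl-4,4a,7,8-tetrahydronaphthalene-2,6(3H,5H)-dione
Product: 8 8,8-ethylenedioxy-11,12,13-trinoreudesm-4-en-3-one
Conditions: TMSOCH2CH2OTMS, TMSOTf (cat.), CH2Cl2, −78 °C; pyridine quench
Reagents that add atoms: 1,2-bis(trimethylsilyloxy)ethane, C[Si](C)(C)OCCO[Si](C)(C)C
Why: Noyori dioxolanation, in which the saturated C8 ketone is ketalised far faster than the conjugated C3 ketone at low temperature and the C4=C5 bond does not migrate, leaving the enone free for the reduction.

Step 6
Reactants: 8 8,8-ethylenedioxy-11,12,13-trinoreudesm-4-en-3-one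
Product: 10 8,8-ethylenedioxy-3-(trimethylsilyloxy)-11,12,13-trinor-5α-eudesm-3-ene, via lithium enolate 9 (not isolated)
Conditions: Li, NH3(l), THF, t-BuOH (1 equiv), −78 → −33 °C; isoprene; NH3 evaporated; TMSCl, Et3N, THF, 0 °C
Reagents that add atoms: chlorotrimethylsilane, C[Si](C)(C)Cl
Why: Dissolving-metal (Birch-type) reduction of the enone with trapping of the regiodefined enolate, in which the C5 carbanion is protonated axially on the α face, anti to the axial C10 methyl, to give the trans-decalin (5α-H), and the C3–C4 lithium enolate is O-silylated before it can equilibrate, the dioxolane being inert.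

Step 7
Reactants: 10 8,8-ethylenedioxy-3-(trimethylsilyloxy)-11,12,13-trinor-5α-eudesm-3-ene
Product: 13 8,8-ethylenedioxy-4α-hydroxy-11,12,13-trinor-5α-eudesman-3-one, via silyloxy epoxide 11 (not isolated), via silyloxy ketone 12 (not isolated)
Conditions: mCPBA (1.05 equiv), NaHCO3, CH2Cl2, −20 → 0 °C; then Bu4NF, AcOH, THF, 0 °C
Reagents that add atoms: 3-chloroperoxybenzoic acid, OOC(=O)c1cccc(Cl)c1
Why: Rubottom oxidation, in which the peracid epoxidises the electron-rich C3=C4 bond from the α face opposite the axial C10 methyl, the silyloxy oxirane opens with 1,4-silyl shift to the 4α-silyloxy ketone, and buffered fluoride frees the tertiary alcohol, fixing C4 as 4α-OH/4β-CH3 without acid that would endanger the ketal.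

Step 8
Reactants: 13 8,8-ethylenedioxy-4α-hydroxy-11,12,13-trinor-5α-eudesman-3-one
Product: 15 3β,4α-dihydroxy-11,12,13-trinor-5α-eudesman-8-one, via diol ketal 14 (not isolated)
Conditions: NaBH4, MeOH, −20 → 0 °C; then 1 M HCl, THF, 25 °C
Reagents that add atoms: water, O
Why: Hydride adds to the C3 carbonyl along the axial trajectory from the α face, because the β face is screened by the syn-axial C14 and C15 methyls as in 4,4-dimethyl-3-keto steroids, giving the equatorial 3β-alcohol trans to the 4α-hydroxyl, and aqueous acid in the same flask hydrolyses the dioxolane to the C8 ketone (borohydride reduction followed by ketal hydrolysis).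

Step 9
Reactants: 15 3β,4α-dihydroxy-11,12,13-trinor-5α-eudesman-8-one
Product: 16 3β,4α-bis(triethylsilyloxy)-11,12,13-trinor-5α-eudesman-8-one
Conditions: TESOTf (2.5 equiv), 2,6-lutidine, CH2Cl2, −78 → 0 °C
Reagents that add atoms: triethylsilyl trifluoromethanesulfonate, CC[Si](CC)(CC)OS(=O)(=O)C(F)(F)F
Why: A silyl triflate with a hindered pyridine base silylates the secondary 3β- and the tertiary 4α-hydroxyl in one operation without enolising the ketone, so that no acidic or sulfonylatable hydroxyl interferes with enolate formation and mesylation in the next two steps (silyl ether protection).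

Step 10
Reactants: 16 3β,4α-bis(triethylsilyloxy)-11,12,13-trinor-5α-eudesman-8-one; 17 acetone
Product: 20 11-hydroxy-3β,4α-bis(triethylsilyloxy)-5α-eudesman-8-one, via lithium enolate 18 (not isolated), via chlorozinc enolate 19 (not isolated)
Conditions: LiN(iPr)2 (LDA, 1.1 equiv), THF, −78 °C; ZnCl2, −78 °C; acetone, −78 → −40 °C; aq NH4Cl
Reagents that add atoms: none
Why: Directed aldol addition, in which the amide base removes the axial 7α-hydrogen because C9 is neopentylic and shielded by the quaternary C10, and the zinc enolate adds to acetone to give a chelated zinc aldolate that resists retro-aldol cleavage, the new C7 centre being of no consequence because it becomes sp2 in step 11.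

Step 11
Reactants: 20 11-hydroxy-3β,4α-bis(triethylsilyloxy)-5α-eudesman-8-one
Product: 22 3β,4α-bis(triethylsilyloxy)-5α-eudesm-7(11)-en-8-one, via mesylate 21 (not isolated)
Conditions: MsCl, Et3N, DMAP (cat.), CH2Cl2, 0 → 25 °C; then DBU, 25 °C
Reagents that add atoms: none
Why: The tertiary alcohol is mesylated through sulfene and the mesylate is expelled by E1cB elimination across C7–C11, DBU also moving any isopropenyl isomer into conjugation, which gives the tetrasubstituted 7(11)-en-8-one (dehydration of an aldol through its sulfonate).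

Step 12
Reactants: 22 3β,4α-bis(triethylsilyloxy)-5α-eudesm-7(11)-en-8-one
Product: 24 11-hydroxy-3β,4α-bis(triethylsilyloxy)-5α-eudesm-6-en-8-one, via hydroperoxide 23 (not isolated)
Conditions: O2, visible light, tetraphenylporphyrin (cat.), CH2Cl2, 0 °C; then PPh3, 0 → 25 °C
Reagents that add atoms: dioxygen, O=O
Why: Schenck ene reaction of singlet oxygen with an enone locked s-cis, in which oxygen bonds to C11 and the hydrogen is taken from C6, the alkyl group geminal to the carbonyl on C7 (the gem effect known for isopropylidene ketones of the pulegone type), so that the double bond moves to C6=C7 and stays conjugated, after which PPh3 reduces the tertiary hydroperoxide to the C11 alcohol; C11 is not stereogenic and C5 is untouched.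

Step 13
Reactants: 24 11-hydroxy-3β,4α-bis(triethylsilyloxy)-5α-eudesm-6-en-8-one
Product: 25 3β,4α,11-trihydroxy-5α-eudesm-6-en-8-one
Conditions: HF·pyridine, pyridine, THF, 0 → 25 °C
Reagents that add atoms: none
Why: Buffered hydrogen fluoride cleaves both triethylsilyl ethers, the mildly acidic medium avoiding the γ-deprotonation at C5 that a basic fluoride source could cause and leaving the tertiary C11 alcohol intact, since its cation would be destabilised by the adjacent enone (fluoride desilylation).

Step 14
Reactants: 25 3β,4α,11-trihydroxy-5α-eudesm-6-en-8-one; 26 angelic acid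
Product: 28 3β-angeloyloxy-4α,11-dihydroxy-5α-eudesm-6-en-8-one, via mixed anhydride 27 (not isolated)
Conditions: 2,4,6-trichlorobenzoyl chloride, Et3N, toluene, 25 °C; then triol 25 added, 75 °C
Reagents that add atoms: none
Why: Yamaguchi-type esterification through the mixed anhydride, in which only the secondary 3β-hydroxyl is acylated (both tertiary hydroxyls are inert), attack occurs at the angeloyl carbonyl because the aroyl carbonyl is shielded by its two ortho chlorines, and the absence of a nucleophilic catalyst or strong base should keep the Z geometry from isomerising to the tiglate.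

**Compound list**

1 | 2-methylcyclopentane-1,3-dione | CC1C(=O)CCC1=O | starting material
2 | ethyl vinyl ketone (pent-1-en-3-one) | C=CC(=O)CC | starting material
3 | 2-methyl-2-(3-oxopentyl)cyclopentane-1,3-dione (achiral) | CCC(=O)CCC1(C)C(=O)CCC1=O | intermediate
4 | (3aS,7aS)-3a-hydroxy-4,7a-dimethylhexahydro-1H-indene-1,5(6H)-dione (cis-fused ketol, OH cis to the angular methyl, C4 undefined) | O=C1CC[C@]2(C)C(=O)CC[C@]2(O)C1C | intermediate
5 | (S)-4,7a-dimethyl-2,3,7,7a-tetrahydro-1H-indene-1,5(6H)-dione | O=C1CC[C@]2(C)C(=O)CCC2=C1C | intermediate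
6 | (1S,7aS)-1-hydroxy-4,7a-dimethyl-1-[(phenylselanyl)methyl]-1,2,3,6,7,7a-hexahydro-5H-inden-5-one (8β-OH, 8α-CH2SePh) | O=C1CC[C@]2(C)[C@](O)(C[Se]c3ccccc3)CCC2=C1C | intermediate
7 | (R)-1,4a-dimethyl-4,4a,7,8-tetrahydronaphthalene-2,6(3H,5H)-dione (11,12,13-trinoreudesm-4-ene-3,8-dione) | O=C1CC[C@]2(C)CC(=O)CCC2=C1C | intermediate
8 | 8,8-ethylenedioxy-11,12,13-trinoreudesm-4-en-3-one | O=C1CC[C@]2(C)CC3(OCCO3)CCC2=C1C | intermediate
9 | lithium 8,8-ethylenedioxy-11,12,13-trinor-5α-eudesm-3-en-3-olate | [Li+].[O-]C=1CC[C@]2(C)CC3(OCCO3)CC[C@H]2C=1C | intermediate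
10 | 8,8-ethylenedioxy-3-(trimethylsilyloxy)-11,12,13-trinor-5α-eudesm-3-ene | C[Si](C)(C)OC=1CC[C@]2(C)CC3(OCCO3)CC[C@H]2C=1C | intermediate
11 | 3α,4α-epoxy-8,8-ethylenedioxy-3β-(trimethylsilyloxy)-11,12,13-trinor-5α-eudesmane | C[Si](C)(C)O[C@@]12CC[C@]3(C)CC4(OCCO4)CC[C@H]3[C@]1(C)O2 | intermediate
12 | 8,8-ethylenedioxy-4α-(trimethylsilyloxy)-11,12,13-trinor-5α-eudesman-3-one | O=C1CC[C@]2(C)CC3(OCCO3)CC[C@H]2[C@]1(C)O[Si](C)(C)C | intermediate
13 | 8,8-ethylenedioxy-4α-hydroxy-11,12,13-trinor-5α-eudesman-3-one (4β-CH3) | O=C1CC[C@]2(C)CC3(OCCO3)CC[C@H]2[C@]1(C)O | intermediate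
14 | 8,8-ethylenedioxy-11,12,13-trinor-5α-eudesmane-3β,4α-diol | O[C@H]1CC[C@]2(C)CC3(OCCO3)CC[C@H]2[C@]1(C)O | intermediate
15 | 3β,4α-dihydroxy-11,12,13-trinor-5α-eudesman-8-one | O[C@H]1CC[C@]2(C)CC(=O)CC[C@H]2[C@]1(C)O | intermediate
16 | 3β,4α-bis(triethylsilyloxy)-11,12,13-trinor-5α-eudesman-8-one | CC[Si](CC)(CC)O[C@H]1CC[C@]2(C)CC(=O)CC[C@H]2[C@]1(C)O[Si](CC)(CC)CC | intermediate
17 | acetone | CC(C)=O | starting material
18 | lithium 7-en-8-olate of 16 | CC[Si](CC)(CC)O[C@H]1CC[C@]2(C)CC([O-])=CC[C@H]2[C@]1(C)O[Si](CC)(CC)CC.[Li+] | intermediate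
19 | chlorozinc 7-en-8-olate of 16 | CC[Si](CC)(CC)O[C@H]1CC[C@]2(C)CC(O[Zn]Cl)=CC[C@H]2[C@]1(C)O[Si](CC)(CC)CC | intermediate
20 | 11-hydroxy-3β,4α-bis(triethylsilyloxy)-5α-eudesman-8-one (7α-H epimer drawn) | CC[Si](CC)(CC)O[C@H]1CC[C@]2(C)CC(=O)[C@@H](C(C)(C)O)C[C@H]2[C@]1(C)O[Si](CC)(CC)CC | intermediate
21 | 11-(methanesulfonyloxy)-3β,4α-bis(triethylsilyloxy)-5α-eudesman-8-one | CC[Si](CC)(CC)O[C@H]1CC[C@]2(C)CC(=O)[C@@H](C(C)(C)OS(C)(=O)=O)C[C@H]2[C@]1(C)O[Si](CC)(CC)CC | intermediate
22 | 3β,4α-bis(triethylsilyloxy)-5α-eudesm-7(11)-en-8-one | CC[Si](CC)(CC)O[C@H]1CC[C@]2(C)CC(=O)C(=C(C)C)C[C@H]2[C@]1(C)O[Si](CC)(CC)CC | intermediate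
23 | 11-hydroperoxy-3β,4α-bis(triethylsilyloxy)-5α-eudesm-6-en-8-one | CC[Si](CC)(CC)O[C@H]1CC[C@]2(C)CC(=O)C(C(C)(C)OO)=C[C@H]2[C@]1(C)O[Si](CC)(CC)CC | intermediate
24 | 11-hydroxy-3β,4α-bis(triethylsilyloxy)-5α-eudesm-6-en-8-one | CC[Si](CC)(CC)O[C@H]1CC[C@]2(C)CC(=O)C(C(C)(C)O)=C[C@H]2[C@]1(C)O[Si](CC)(CC)CC | intermediate
25 | 3β,4α,11-trihydroxy-5α-eudesm-6-en-8-one | O[C@H]1CC[C@]2(C)CC(=O)C(C(C)(C)O)=C[C@H]2[C@]1(C)O | intermediate
26 | angelic acid ((Z)-2-methylbut-2-enoic acid) | C/C=C(/C)C(=O)O | starting material
27 | angelic 2,4,6-trichlorobenzoic anhydride | C/C=C(/C)C(=O)OC(=O)c1c(Cl)cc(Cl)cc1Cl | intermediate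
28 | 3β-angeloyloxy-4α,11-dihydroxy-5α-eudesm-6-en-8-one (CNP0261892.1) | C/C=C(/C)C(=O)O[C@H]1CC[C@]2(C)CC(=O)C(C(C)(C)O)=C[C@H]2[C@]1(C)O | target

**Totals**

Total step count: 14. Longest linear sequence: 14 steps (fully linear from 1 and 2 to 28).

**Steps most likely to fail**

Step 3. The organolithium may lose chemoselectivity, adding in part to the conjugated C3 carbonyl or abstracting a proton instead of adding to C8. The fallback sets out from 5 and masks the enone first. Triethyl orthoformate and catalytic TsOH in ethanol should convert only the conjugated ketone into its 3-ethoxy-3,5-dienol ether F1, as in the classical enol-ether masking of 4-en-3-ones beside a hindered cyclopentanone. PhSeCH2Li, pre-mixed with anhydrous CeCl3 to make it non-basic towards the now allylic C7 hydrogens, then adds to the only carbonyl left and gives dienol ether carbinol F2. Dilute aqueous HCl in THF hydrolyses the enol ether back to the conjugated ketone, and the route is rejoined at 6.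

Step 4. The hydroxyl may close onto the silver-activated CH2 to give a spiro-oxirane instead of the 1,2-shift, or the C7 methylene may migrate in place of C10. The fallback sets out from 5 and drives the shift with a sulfur-stabilised cation instead of a primary selenium leaving group. LiCH(SPh)2 (from bis(phenylsulfanyl)methane and n-BuLi, THF, −78 °C) adds to C8 to give dithioacetal carbinol F3. CuOSO2CF3 with iPr2NEt in warm benzene removes one thiolate, and the thionium ion so formed accepts the more substituted C10, giving phenylsulfanyl dione F4. SmI2 in THF/MeOH at −78 °C cleaves the C9–S bond, and the route is rejoined at 7.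

Step 12. Hydrogen abstraction may occur from the C12/C13 methyls instead of C6, or the electron-poor alkene may take up oxygen so slowly that the sensitiser bleaches. The fallback sets out from 20 and bypasses steps 11 and 12 by dehydrogenating instead of oxygenating. TMSOTf and Et3N in CH2Cl2 at 0 °C silylate the C11 hydroxyl (which blocks retro-aldol cleavage) and convert the ketone into the more substituted enol ether, bis(trimethylsilyl) enol ether F5. Saegusa–Ito oxidation with Pd(OAc)2 in MeCN can only form the C6=C7 enone, because C10 carries no hydrogen, and gives silyloxy enone F6. HF·pyridine under the conditions of step 13 removes all three silyl groups, and the route is rejoined at 25.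

**Further compounds**

F1 | step 3 | (S)-5-ethoxy-4,7a-dimethyl-2,6,7,7a-tetrahydro-1H-inden-1-one | CCOC=1CC[C@]2(C)C(=O)CC=C2C=1C
F2 | step 3 | (1S,7aS)-5-ethoxy-4,7a-dimethyl-1-[(phenylselanyl)methyl]-2,6,7,7a-tetrahydro-1H-inden-1-ol | CCOC=1CC[C@]2(C)[C@](O)(C[Se]c3ccccc3)CC=C2C=1C
F3 | step 4 | (1S,7aS)-1-[bis(phenylsulfanyl)methyl]-1-hydroxy-4,7a-dimethyl-1,2,3,6,7,7a-hexahydro-5H-inden-5-one | O=C1CC[C@]2(C)[C@](O)(C(Sc3ccccc3)Sc3ccccc3)CCC2=C1C
F4 | step 4 | 9-(phenylsulfanyl)-11,12,13-trinoreudesm-4-ene-3,8-dione (C9 undefined) | O=C1CC[C@]2(C)C(Sc3ccccc3)C(=O)CCC2=C1C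
F5 | step 12 | 3β,4α-bis(triethylsilyloxy)-8,11-bis(trimethylsilyloxy)-5α-eudesm-7-ene | CC[Si](CC)(CC)O[C@H]1CC[C@]2(C)CC(O[Si](C)(C)C)=C(C(C)(C)O[Si](C)(C)C)C[C@H]2[C@]1(C)O[Si](CC)(CC)CC
F6 | step 12 | 3β,4α-bis(triethylsilyloxy)-11-(trimethylsilyloxy)-5α-eudesm-6-en-8-one | CC[Si](CC)(CC)O[C@H]1CC[C@]2(C)CC(=O)C(C(C)(C)O[Si](C)(C)C)=C[C@H]2[C@]1(C)O[Si](CC)(CC)CC
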